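**Retrosynthetic overview**

- The target is a 2H-chromene with one quaternary stereocentre (C2, R). The last operations are formation of the C3=C4 alkene by loss of methanol from a 4-methoxychroman and removal of a phenol acetate from the feruloyl unit.
- Key disconnection: C3–C4 and O1–C2 of the pyran ring. The strategy rests on O1–C8a–C4a–C4 being a 1-oxadiene (an O-methylated ortho-quinone methide) latent in 5-acetyl-2-hydroxy-3-methoxybenzaldehyde plus trimethyl orthoformate, and on C2–C3 being the 1,1-disubstituted alkene of 2-methylallyl 4-O-acetylferulate, which already carries the C2 methyl group and the CH2O-feruloyl arm.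
- The aldehyde comes from acetovanillone by ortho-formylation; the alkene comes from ferulic acid by O-acetylation and esterification with 2-methylprop-2-en-1-ol.
- Ring order: both benzene rings are bought; the pyran ring is the only ring made, in the key step, where a confined chiral Brønsted acid sets C2.

Key step: step 4

Assumption: which antipode of the confined acid leads to the 2R series cannot be predicted and would be fixed by a screening run. The cycloadduct is written as its (2R,4R) isomer; any (2R,4S) epimer formed with it would be taken on unseparated, since step 5 removes the C4 centre.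

**Step 1**
Reactants: 1 acetovanillone
Product: 2 5-acetyl-2-hydroxy-3-methoxybenzaldehyde
Conditions: hexamethylenetetramine (2 equiv), CF3CO2H, 85 °C; then 3 M aq. HCl, 60 °C
Reagents that add atoms: hexamethylenetetramine C1N2CN3CN1CN(C2)C3; water O
Why: Duff formylation, in which the iminium electrophile enters the only free position ortho to the phenol (also meta to the acetyl group) and hydride transfer followed by hydrolysis should give the salicylaldehyde.

**Step 2**
Reactants: 3 ferulic acid
Product: 4 4-O-acetylferulic acid
Conditions: Ac2O (1.2 equiv), aq. NaOH (2 equiv), 0 °C to rt; then aq. HCl to pH 2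
Reagents that add atoms: acetic anhydride CC(=O)OC(C)=O
Why: Schotten–Baumann O-acetylation of the phenoxide in cold aqueous base, with the carboxylate left unchanged and the product precipitated on acidification.

**Step 3**
Reactants: 4 4-O-acetylferulic acid, 5 2-methylprop-2-en-1-ol
Product: 7 2-methylallyl (E)-3-(4-acetoxy-3-methoxyphenyl)acrylate, via 4-O-acetylferuloyl chloride 6 (not isolated)
Conditions: (COCl)2, cat. DMF, CH2Cl2, 0 °C to rt; concentrate; then 5, pyridine, CH2Cl2, 0 °C to rt
Reagents that add atoms: none
Why: Acyl chloride formation by Vilsmeier-type activation followed by pyridine-mediated acylation of the primary allylic alcohol, conditions under which the aryl acetate and the E-alkene should be untouched.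

**Step 4**
Reactants: 2 5-acetyl-2-hydroxy-3-methoxybenzaldehyde (1 equiv), 7 2-methylallyl (E)-3-(4-acetoxy-3-methoxyphenyl)acrylate (1.5 equiv), 8 trimethyl orthoformate (1.5 equiv)
Product: 11 [(2R,4R)-6-acetyl-4,8-dimethoxy-2-methyl-3,4-dihydro-2H-chromen-2-yl]methyl (E)-3-(4-acetoxy-3-methoxyphenyl)acrylate, via dimethyl acetal 9 (not isolated), via O-methyl oxocarbenium ion 10 (not isolated)
Conditions: confined imidodiphosphorimidate acid (5 mol %; two 3,3'-bis[3,5-(CF3)2C6H3]-BINOL phosphorus units bridged by NH, each P=N–SO2CF3; antipode chosen to give 2R), 5 Å MS, toluene, −20 to 0 °C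
Reagents that add atoms: none
Why: Proposed new method: acid-catalysed exchange of 2 with 8 should give dimethyl acetal 9, which the strong confined acid ionises to O-methyl oxocarbenium ion 10, an O-alkylated ortho-quinone methide (O1–C8a–C4a–C4) hydrogen-bonded through its phenol to the chiral anion; the CH2 terminus of the methallyl alkene of 7 attacks C4 and the charge developing at the tertiary carbon is quenched by the phenol oxygen, so that C3–C4 and O1–C2 form in one asynchronous inverse-demand hetero-[4+2] event and the proton returns to the catalyst. The closest known reactions are the achiral strong-acid three-component assembly of 4-alkoxychromans from salicylaldehydes, orthoformates and alkenes and the chiral-acid cycloadditions of ortho-quinone methides with styrenes, enol ethers or tethered alkenes; an enantioselective intermolecular version with a prochiral, unactivated 1,1-disubstituted alkene has not been shown. The pyran ring closes in the [4+2] mode, O1 bonding to C2 within a six-membered array (in the stepwise limit a 6-endo capture of the tertiary cation by the ortho phenol). C2 is fixed by the alkene face on which both bonds form (the Re face of the carbon bearing CH3 and CH2O-acyl gives 2R), which the confined anion must select by telling the small methyl group from the long acyloxymethyl arm. C4 follows from the face of 10 and the endo or exo approach and is drawn 4R, but it need not be controlled because step 5 removes this centre, so any (2R,4S) epimer formed alongside would be carried forward unseparated. The step therefore needs alkene-face control and chemoselectivity, and the substrates secure the latter: the cinnamate alkene and the acetylated guaiacyl ring of 7 are too electron-poor to attack 10, and the acetyl group para to O1 raises the electrophilicity of 10 to meet the modest nucleophilicity of the ester-bearing alkene.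

**Step 5**
Reactants: 11 [(2R,4R)-6-acetyl-4,8-dimethoxy-2-methyl-3,4-dihydro-2H-chromen-2-yl]methyl (E)-3-(4-acetoxy-3-methoxyphenyl)acrylate
Product: 12 [(2R)-6-acetyl-8-methoxy-2-methyl-2H-chromen-2-yl]methyl (E)-3-(4-acetoxy-3-methoxyphenyl)acrylate
Conditions: camphor-10-sulfonic acid (20 mol %), 5 Å MS, toluene, 80 °C
Reagents that add atoms: none
Why: Acid-promoted E1 elimination, in which protonation of the C4 methoxy group, ionisation to the benzylic cation stabilised by the ortho ring oxygen and loss of a C3 proton should give the conjugated C3=C4 alkene whatever the configuration at C4, without touching the quaternary C2 centre.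

**Step 6**
Reactants: 12 [(2R)-6-acetyl-8-methoxy-2-methyl-2H-chromen-2-yl]methyl (E)-3-(4-acetoxy-3-methoxyphenyl)acrylate
Product: 13 [(2R)-6-acetyl-8-methoxy-2-methyl-2H-chromen-2-yl]methyl (E)-3-(4-hydroxy-3-methoxyphenyl)acrylate (CNP0168033.1)
Conditions: pyrrolidine (3 equiv), THF, 0 °C to rt; dilute aq. citric acid work-up
Reagents that add atoms: none
Why: Chemoselective aminolysis, in which the aryl acetate with its phenoxide leaving group is cleaved by the secondary amine far faster than the alkyl cinnamate is aminolysed or attacked in conjugate fashion, so the ester link and C2 should be unaffected.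

**Compound list**

1 | acetovanillone (1-(4-hydroxy-3-methoxyphenyl)ethanone) | CC(=O)c1ccc(O)c(OC)c1 | starting material
2 | 5-acetyl-2-hydroxy-3-methoxybenzaldehyde | CC(=O)c1cc(OC)c(O)c(C=O)c1 | intermediate
3 | ferulic acid | COc1cc(/C=C/C(=O)O)ccc1O | starting material
4 | 4-O-acetylferulic acid | COc1cc(/C=C/C(=O)O)ccc1OC(C)=O | intermediate
5 | 2-methylprop-2-en-1-ol | C=C(C)CO | starting material
6 | 4-O-acetylferuloyl chloride | COc1cc(/C=C/C(Cl)=O)ccc1OC(C)=O | intermediate
7 | 2-methylallyl (E)-3-(4-acetoxy-3-methoxyphenyl)acrylate | C=C(C)COC(=O)/C=C/c1ccc(OC(C)=O)c(OC)c1 | intermediate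
8 | trimethyl orthoformate | COC(OC)OC | starting material
9 | 1-[3-(dimethoxymethyl)-4-hydroxy-5-methoxyphenyl]ethanone (dimethyl acetal of 2) | CC(=O)c1cc(OC)c(O)c(C(OC)OC)c1 | intermediate
10 | O-methyl oxocarbenium ion derived from 9 (cation paired with the catalyst anion) | CC(=O)c1cc(OC)c(O)c(C=[O+]C)c1 | intermediate
11 | [(2R,4R)-6-acetyl-4,8-dimethoxy-2-methyl-3,4-dihydro-2H-chromen-2-yl]methyl (E)-3-(4-acetoxy-3-methoxyphenyl)acrylate | CC(=O)Oc1ccc(/C=C/C(=O)OC[C@@]2(C)C[C@@H](OC)c3cc(C(C)=O)cc(OC)c3O2)cc1OC | intermediate
12 | [(2R)-6-acetyl-8-methoxy-2-methyl-2H-chromen-2-yl]methyl (E)-3-(4-acetoxy-3-methoxyphenyl)acrylate | CC(=O)Oc1ccc(/C=C/C(=O)OC[C@@]2(C)C=Cc3cc(C(C)=O)cc(OC)c3O2)cc1OC | intermediate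
13 | [(2R)-6-acetyl-8-methoxy-2-methyl-2H-chromen-2-yl]methyl (E)-3-(4-hydroxy-3-methoxyphenyl)acrylate | COc1cc(/C=C/C(=O)OC[C@@]2(C)C=Cc3cc(C(C)=O)cc(OC)c3O2)ccc1O | target

**Step count**

Total steps: 6. Longest linear sequence: 5 steps (3 → 4 → 7 → 11 → 12 → 13).

**Steps most likely to fail**

1. Step 4 (proposed new method). Possible failures:
   - Discrimination of the two alkene faces may be poor, because only the pocket distinguishes methyl from acyloxymethyl, which would give low enantiomeric purity at C2.
   - The weakly nucleophilic alkene may add slowly, so that reversible acetal oligomerisation or ketalisation of the aryl ketone takes over.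
   - The charge developing at C2 may be diverted by participation of the neighbouring ester carbonyl.

   Fallback (known chemistry), setting out from 2, 7 and 8: the same three components are combined under an achiral strong acid ((CF3SO2)2NH, 5 mol %, CH2Cl2, 0 °C to rt), the established racemic three-component chroman synthesis, to give the racemic 4-methoxychroman F1 as a mixture of C4 epimers. Methanol is eliminated under the conditions of step 5 to give the racemic chromene acetate F2. Preparative chromatography on a chiral stationary phase (amylose tris(3,5-dimethylphenylcarbamate), supercritical CO2/MeOH) then separates the enantiomers. The 2R enantiomer is 12, where the route is rejoined; the 2S chromene acetate F3 is set aside. The absolute configuration of the collected fraction would have to be assigned, for example by comparing its circular dichroism with a computed spectrum.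

2. Step 5. Possible failures:
   - Ionisation at C4 may be sluggish, because the acetyl group para to O1 weakens the donation of the ring oxygen.
   - Forcing the acid or the temperature may erode the C2 configuration through reversible C2–O1 ionisation, or oligomerise the chromene through its styrene-like alkene.

   Fallback, setting out from 11: the benzylic C4–OMe bond is cleaved with Me3SiI made in the flask (Me3SiCl, NaI, MeCN, 0 °C) to give the 4-iodochroman F4. The dialkyl benzylic ether oxygen should be silylated in preference to the less basic aryl ether oxygens. Without purification F4 is treated with DBU in toluene at rt, and E2 loss of hydrogen iodide across C3–C4 under non-acidic conditions should give 12, where the route is rejoined.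

3. Step 1. Possible failures:
   - Electrophilic substitution on the acetyl-deactivated ring may stall.
   - Prolonged heating with hexamethylenetetramine may give tarry condensation products.

   Fallback, setting out from 1: Lederer–Manasse hydroxymethylation of the phenoxide (aq. formaldehyde, aq. NaOH, rt) at its only free ortho position gives the salicyl alcohol 1-[4-hydroxy-3-(hydroxymethyl)-5-methoxyphenyl]ethanone F5. The α-methyl group of the ketone is protected from aldol reaction by the vinylogous carboxylate character of the phenoxide. Oxidation of the benzylic alcohol with activated MnO2 in EtOAc then rejoins the route at 2.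

**Further compounds**

F1 | step 4 | racemic (6-acetyl-4,8-dimethoxy-2-methyl-3,4-dihydro-2H-chromen-2-yl)methyl (E)-3-(4-acetoxy-3-methoxyphenyl)acrylate (mixture of C4 epimers) | CC(=O)Oc1ccc(/C=C/C(=O)OCC2(C)CC(OC)c3cc(C(C)=O)cc(OC)c3O2)cc1OC
F2 | step 4 | racemic (6-acetyl-8-methoxy-2-methyl-2H-chromen-2-yl)methyl (E)-3-(4-acetoxy-3-methoxyphenyl)acrylate | CC(=O)Oc1ccc(/C=C/C(=O)OCC2(C)C=Cc3cc(C(C)=O)cc(OC)c3O2)cc1OC
F3 | step 4 | [(2S)-6-acetyl-8-methoxy-2-methyl-2H-chromen-2-yl]methyl (E)-3-(4-acetoxy-3-methoxyphenyl)acrylate | CC(=O)Oc1ccc(/C=C/C(=O)OC[C@]2(C)C=Cc3cc(C(C)=O)cc(OC)c3O2)cc1OC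
F4 | step 5 | [(2R)-6-acetyl-4-iodo-8-methoxy-2-methyl-3,4-dihydro-2H-chromen-2-yl]methyl (E)-3-(4-acetoxy-3-methoxyphenyl)acrylate (C4 epimers) | CC(=O)Oc1ccc(/C=C/C(=O)OC[C@@]2(C)CC(I)c3cc(C(C)=O)cc(OC)c3O2)cc1OC
F5 | step 1 | 1-[4-hydroxy-3-(hydroxymethyl)-5-methoxyphenyl]ethanone | CC(=O)c1cc(CO)c(O)c(OC)c1
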